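**Plan**

- The retrosynthesis opens rings A and B together by cutting C1–C2 and C9–C10. In ring A the 2α-hydroxyl is 1,3 to quaternary C10 (C2–C1–C10), so C2 becomes an aldehyde carbon and C20–C10=C1 an isopropenyl group on C5. Ring B reopens to the (E)-C8=C9 alkene.
- The acyclic trienal is then cut at C4–C5 (the sigma bond of an Ireland–Claisen rearrangement), at C10=C1 and C10–C20 (acid → methyl ketone → methylene), and at the two ester C–O bonds.
- Forward: farnesol gives a C13 acid (C5–C9, C11–C17, plus one added carbon, C10); prenyl acetate gives the allylic alcohol (C2–C4, C18, C19). Esterification and [3,3] rearrangement join them at C4–C5.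
- Then C20 and C1 are added, both silyl ethers are exchanged for the two esters, and the vinyl group is turned into the C2 aldehyde. Ring A and then ring B close in the last flask.
- Stereochemistry: C4 and C5 come from the chair Claisen transition state ((E)-allyl part, E(O)-boron enolate) under a chiral boron controller. C2, C10 and C9 come from the chair–chair cyclization, steered by C4/C5 and the (E)-C8=C9 geometry. The 13E alkene is carried from farnesol.

Key step: step 18

Remarks before the steps:
- Locants C1–C20 in the text are the labdane locants of the target; the systematic names in the compound list carry their own numbering.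
- Assumption: the (R,R)-diazaborolidine controller is taken to give the (2S,3S) acid 15. If its sense of induction is the opposite, the (S,S) enantiomer is used with no other change.

**Route**

Step 1
Reactants: 1 (2E,6E)-farnesol
Product: 2 (2E,6E)-farnesyl tert-butyldiphenylsilyl ether
Conditions: t-BuPh2SiCl, imidazole, DMF, 0 °C → rt
Reagents that add atoms: tert-butyl(chloro)diphenylsilane, CC(C)(C)[Si](Cl)(c1ccccc1)c1ccccc1
Why: Imidazole-promoted silylation of the primary allylic alcohol gives an ether that should survive the acidic, oxidative and organolithium steps up to step 13.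

Step 2
Reactants: 2 (2E,6E)-farnesyl tert-butyldiphenylsilyl ether
Product: 4 racemic terminal (farnesol 10,11) epoxide of 2, via bromohydrin 3 (not isolated)
Conditions: NBS, THF/H2O, 0 °C; then K2CO3, MeOH, rt
Reagents that add atoms: water, O; N-bromosuccinimide, O=C1CCC(=O)N1Br (its bromine stands in 3 only)
Why: Bromohydrin formation in aqueous THF is known to pick the terminal, most exposed trisubstituted alkene of a polyprenyl chain, and base then closes the epoxide by intramolecular Williamson reaction; its configuration is irrelevant because step 3 destroys it.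

Step 3
Reactants: 4 racemic terminal epoxide
Product: 5 (4E,8E)-10-silyloxy-4,8-dimethyldeca-4,8-dienal
Conditions: HIO4·2H2O, THF/Et2O, 0 °C
Reagents that add atoms: none
Why: Periodic acid opens the epoxide to the diol and cleaves it (Malaprade glycol cleavage), removing acetone and leaving the aldehyde carbon that becomes C5.

Step 4
Reactants: 5 (4E,8E)-10-silyloxy-4,8-dimethyldeca-4,8-dienal
Product: 7 (5E,9E)-11-silyloxy-5,9-dimethylundeca-5,9-dienal, via methyl enol ether 6 (not isolated)
Conditions: MeOCH2PPh3Cl, KN(SiMe3)2, THF, −78 → 0 °C; then 2 M aq. HCl, rt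
Reagents that add atoms: (methoxymethyl)triphenylphosphonium chloride, COC[P+](c1ccccc1)(c1ccccc1)c1ccccc1.[Cl-]; water, O
Why: Wittig methoxymethylenation followed by hydrolysis of the enol ether is the standard one-carbon homologation of an aldehyde, and the added carbon becomes C10.

Step 5
Reactants: 7 (5E,9E)-11-silyloxy-5,9-dimethylundeca-5,9-dienal
Product: 8 (5E,9E)-11-silyloxy-5,9-dimethylundeca-5,9-dienoic acid
Conditions: NaClO2, NaH2PO4, 2-methylbut-2-ene, t-BuOH/H2O, 0 °C → rt
Reagents that add atoms: sodium chlorite, [Na+].[O-]Cl=O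
Why: Pinnick oxidation converts the aldehyde into the acid while the scavenger alkene protects the two trisubstituted alkenes from hypochlorite.

Step 6
Reactants: 9 prenyl acetate
Product: 10 (2E)-4-hydroxy-3-methylbut-2-en-1-yl acetate
Conditions: SeO2 (cat.), t-BuOOH, CH2Cl2, rt
Reagents that add atoms: tert-butyl hydroperoxide, CC(C)(C)OO
Why: Riley allylic oxidation (ene reaction, then [2,3] shift) hydroxylates the methyl group trans to the acetoxymethyl chain, so the (E)-allylic alcohol that later becomes C19–O should form.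

Step 7
Reactants: 10 (2E)-4-hydroxy-3-methylbut-2-en-1-yl acetate
Product: 11 (2E)-4-(tert-butyldimethylsilyloxy)-3-methylbut-2-en-1-yl acetate
Conditions: t-BuMe2SiCl, imidazole, DMF, rt
Reagents that add atoms: tert-butyl(chloro)dimethylsilane, CC(C)(C)[Si](C)(C)Cl
Why: Silylation masks the future C19 oxygen as an ether that tolerates the enolisation and methyllithium steps.

Step 8
Reactants: 11 (2E)-4-(tert-butyldimethylsilyloxy)-3-methylbut-2-en-1-yl acetate
Product: 12 (2E)-4-(tert-butyldimethylsilyloxy)-3-methylbut-2-en-1-ol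
Conditions: K2CO3 (cat.), MeOH, 0 °C → rt
Reagents that add atoms: none
Why: Base-catalysed transesterification with methanol removes the acetate and leaves the silyl ether in place.

Step 9
Reactants: 8 (5E,9E)-11-silyloxy-5,9-dimethylundeca-5,9-dienoic acid; 12 (2E)-4-(tert-butyldimethylsilyloxy)-3-methylbut-2-en-1-ol
Product: 13 allylic ester of 8 with 12
Conditions: DCC, DMAP (cat.), CH2Cl2, 0 °C → rt
Reagents that add atoms: none
Why: Steglich esterification joins the two fragments under neutral conditions that leave both silyl ethers and all alkene geometries intact.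

Step 10
Reactants: 13 allylic ester of 8 with 12
Product: 15 (2S,3S)-2-alkyl-3-methyl-3-(silyloxymethyl)pent-4-enoic acid, via boron ketene acetal 14 (not isolated)
Conditions: (4R,5R)-2-bromo-1,3-bis{[3,5-bis(trifluoromethyl)phenyl]sulfonyl}-4,5-diphenyl-1,3,2-diazaborolidine (1.3 equiv), Et3N, toluene/hexane, −78 °C; then 4 °C → rt; aq. work-up
Reagents that add atoms: none
Why: Soft enolisation with the chiral B–Br reagent and Et3N in a non-polar medium gives the E(O)-boron ketene acetal (chain trans to O–B), which undergoes the enantioselective Ireland–Claisen rearrangement through a chair with CH2OSi equatorial and methyl axial on the (E)-allyl part, which fixes the C4/C5 relative configuration, while the chiral bis-sulfonamide ligand on boron selects the enolate face and so the absolute configuration.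

Step 11
Reactants: 15 (2S,3S)-pent-4-enoic acid
Product: 16 (3S,4S)-methyl ketone (hex-5-en-2-one)
Conditions: MeLi (3 equiv), Et2O, 0 °C → rt; inverse quench into cold 1 M HCl
Reagents that add atoms: methyllithium, [Li]C
Why: Addition of methyllithium to the lithium carboxylate gives a geminal dilithium alkoxide that releases the ketone only on quench, so over-addition and epimerisation at C5 should not occur; the new methyl group is C20.

Step 12
Reactants: 16 (3S,4S)-methyl ketone
Product: 17 (3S,4R)-bis-silyl ether with isopropenyl and vinyl groups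
Conditions: Zn, CH2Br2, TiCl4, THF/CH2Cl2, 0 °C → rt
Reagents that add atoms: dibromomethane, BrCBr
Why: Takai–Lombardo methylenation is non-basic, so the hindered α-branched methyl ketone should give the 1,1-disubstituted alkene (C10=C1) without epimerisation at C5.

Step 13
Reactants: 17 (3S,4R)-bis-silyl ether
Product: 18 (10R,11S)-diol (C15–OH and C19–OH free)
Conditions: Bu4NF (3 equiv), THF, rt
Reagents that add atoms: none
Why: Fluoride-mediated desilylation removes both silyl ethers in one operation from a substrate that now carries only alkenes.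

Step 14
Reactants: 18 (10R,11S)-diol; 19 methyl 4-chloro-4-oxobutanoate
Product: 20 C15 methyl succinate with free C19 hydroxyl
Conditions: 19 (1.05 equiv), pyridine, CH2Cl2, −40 °C
Reagents that add atoms: none
Why: Pyridine-mediated acylation at low temperature should take the unhindered primary allylic C15 hydroxyl well before the neopentyl C19 hydroxyl on quaternary C4.

Step 15
Reactants: 20 C15 methyl succinate; 21 isovaleryl chloride
Product: 22 diester bearing the vinyl group
Conditions: 21, pyridine, DMAP (cat.), CH2Cl2, 0 °C → rt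
Reagents that add atoms: none
Why: DMAP-catalysed acylation esterifies the remaining hindered primary alcohol and completes both ester groups of the target.

Step 16
Reactants: 22 diester bearing the vinyl group
Product: 24 primary C2 alcohol, via catechol alkylboronate 23 (not isolated)
Conditions: catecholborane, ClRh(PPh3)3 (3 mol %), THF, 0 °C → rt; then pH 7 phosphate buffer, H2O2, THF/EtOH, 0 °C
Reagents that add atoms: catecholborane, B1Oc2ccccc2O1 (its boron stands in 23 only); hydrogen peroxide, OO
Why: Rhodium-catalysed hydroboration is highly sensitive to alkene substitution, so the monosubstituted vinyl group (which cannot isomerise, C4 being quaternary) should react anti-Markovnikov in preference to the isopropenyl and trisubstituted alkenes, and buffered peroxide oxidation then gives the alcohol without ester hydrolysis.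

Step 17
Reactants: 24 primary C2 alcohol
Product: 25 trienal (cyclization precursor)
Conditions: Dess–Martin periodinane, CH2Cl2, 0 °C → rt
Reagents that add atoms: none
Why: Dess–Martin oxidation gives the aldehyde under neutral conditions that touch neither the esters nor the alkenes, and the crude aldehyde is taken on at once.

Step 18
Reactants: 25 trienal
Product: 26 target CNP0118741.1
Conditions: MeAlCl2 (5 equiv, 1 M in hexane), CH2Cl2, −78 → −40 °C; aq. KNaC4H4O6 work-up
Reagents that add atoms: none
Why: Proposed new method: MeAlCl2 binds the C2 aldehyde, the terminal carbon C1 of the isopropenyl group adds to it (C1–C2, ring A, Prins closure by 6-endo attack of the alkene with both alkene carbons in the ring), the resulting tertiary C10 cation is captured by C9 of the (E)-C8=C9 alkene (C9–C10, ring B, 6-endo-trig), and the C8 cation loses H7, the proton being taken up by Al–CH3 as methane. The closest known reactions are the MeAlCl2- and Me2AlCl-promoted type 2 carbonyl-ene and Prins cyclizations of 5-methylhex-5-enals and the stepwise closure of monocyclic cyclohexyl cations onto trisubstituted alkenes to trans-decalins. C2 is set in the ring A chair, where the aluminium-bound oxygen lies equatorial to avoid the axial C19 acyloxymethyl group on C4, giving the 2α-hydroxyl. C10 and C9 are set in a chair–chair transition state: the equatorial C6 chain on preset C5 delivers C9 equatorially (trans fusion, axial C20) and the (E)-alkene places C11 equatorial (9α-H). The step needs alkene capture of the C10 cation to outrun ene-type loss of a C20 proton and chloride transfer, which excess MeAlCl2 at low temperature (zwitterion without a basic counter-ion) should favour, and it needs the cascade to stop at the bicycle, which the electron-poor allylic succinate alkene C13=C14 secures. Loss of H7 rather than H17 follows the usual preference for the endocyclic trisubstituted alkene, and the exocyclic isomer would be removed on AgNO3-impregnated silica.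

**Compound list**

1 | (2E,6E)-farnesol, (2E,6E)-3,7,11-trimethyldodeca-2,6,10-trien-1-ol | CC(C)=CCC/C(C)=C/CC/C(C)=C/CO | starting material
2 | tert-butyl(diphenyl){[(2E,6E)-3,7,11-trimethyldodeca-2,6,10-trien-1-yl]oxy}silane | CC(C)=CCC/C(C)=C/CC/C(C)=C/CO[Si](c1ccccc1)(c1ccccc1)C(C)(C)C | intermediate
3 | racemic (6E,10E)-3-bromo-12-[(tert-butyldiphenylsilyl)oxy]-2,6,10-trimethyldodeca-6,10-dien-2-ol | CC(C)(O)C(Br)CC/C(C)=C/CC/C(C)=C/CO[Si](c1ccccc1)(c1ccccc1)C(C)(C)C | intermediate
4 | racemic tert-butyl{[(2E,6E)-9-(3,3-dimethyloxiran-2-yl)-3,7-dimethylnona-2,6-dien-1-yl]oxy}diphenylsilane | CC1(C)OC1CC/C(C)=C/CC/C(C)=C/CO[Si](c1ccccc1)(c1ccccc1)C(C)(C)C | intermediate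
5 | (4E,8E)-10-[(tert-butyldiphenylsilyl)oxy]-4,8-dimethyldeca-4,8-dienal | O=CCC/C(C)=C/CC/C(C)=C/CO[Si](c1ccccc1)(c1ccccc1)C(C)(C)C | intermediate
6 | tert-butyl{[(2E,6E)-11-methoxy-3,7-dimethylundeca-2,6,10-trien-1-yl]oxy}diphenylsilane (E/Z mixture at the enol ether) | COC=CCC/C(C)=C/CC/C(C)=C/CO[Si](c1ccccc1)(c1ccccc1)C(C)(C)C | intermediate
7 | (5E,9E)-11-[(tert-butyldiphenylsilyl)oxy]-5,9-dimethylundeca-5,9-dienal | O=CCCC/C(C)=C/CC/C(C)=C/CO[Si](c1ccccc1)(c1ccccc1)C(C)(C)C | intermediate
8 | (5E,9E)-11-[(tert-butyldiphenylsilyl)oxy]-5,9-dimethylundeca-5,9-dienoic acid | OC(=O)CCC/C(C)=C/CC/C(C)=C/CO[Si](c1ccccc1)(c1ccccc1)C(C)(C)C | intermediate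
9 | prenyl acetate, 3-methylbut-2-en-1-yl acetate | CC(=O)OCC=C(C)C | starting material
10 | (2E)-4-hydroxy-3-methylbut-2-en-1-yl acetate | CC(=O)OC/C=C(\C)CO | intermediate
11 | (2E)-4-[(tert-butyldimethylsilyl)oxy]-3-methylbut-2-en-1-yl acetate | CC(=O)OC/C=C(\C)CO[Si](C)(C)C(C)(C)C | intermediate
12 | (2E)-4-[(tert-butyldimethylsilyl)oxy]-3-methylbut-2-en-1-ol | OC/C=C(\C)CO[Si](C)(C)C(C)(C)C | intermediate
13 | (2E)-4-[(tert-butyldimethylsilyl)oxy]-3-methylbut-2-en-1-yl (5E,9E)-11-[(tert-butyldiphenylsilyl)oxy]-5,9-dimethylundeca-5,9-dienoate | CC(C)(C)[Si](C)(C)OC/C(C)=C/COC(=O)CCC/C(C)=C/CC/C(C)=C/CO[Si](c1ccccc1)(c1ccccc1)C(C)(C)C | intermediate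
14 | boron ketene acetal of 13: enolate oxygen bound to the (4R,5R)-1,3-bis{[3,5-bis(trifluoromethyl)phenyl]sulfonyl}-4,5-diphenyl-1,3,2-diazaborolidin-2-yl group, alkyl chain trans to O–B | CC(C)(C)[Si](C)(C)OC/C(C)=C/CO/C(OB1N(S(=O)(=O)c2cc(cc(c2)C(F)(F)F)C(F)(F)F)[C@H](c2ccccc2)[C@@H](c2ccccc2)N1S(=O)(=O)c1cc(cc(c1)C(F)(F)F)C(F)(F)F)=C\CC/C(C)=C/CC/C(C)=C/CO[Si](c1ccccc1)(c1ccccc1)C(C)(C)C | intermediate
15 | (2S,3S)-3-{[(tert-butyldimethylsilyl)oxy]methyl}-2-[(3E,7E)-9-[(tert-butyldiphenylsilyl)oxy]-3,7-dimethylnona-3,7-dien-1-yl]-3-methylpent-4-enoic acid | C=C[C@](C)(CO[Si](C)(C)C(C)(C)C)[C@@H](C(O)=O)CC/C(C)=C/CC/C(C)=C/CO[Si](c1ccccc1)(c1ccccc1)C(C)(C)C | intermediate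
16 | (3S,4S)-4-{[(tert-butyldimethylsilyl)oxy]methyl}-3-[(3E,7E)-9-[(tert-butyldiphenylsilyl)oxy]-3,7-dimethylnona-3,7-dien-1-yl]-4-methylhex-5-en-2-one | C=C[C@](C)(CO[Si](C)(C)C(C)(C)C)[C@@H](C(C)=O)CC/C(C)=C/CC/C(C)=C/CO[Si](c1ccccc1)(c1ccccc1)C(C)(C)C | intermediate
17 | (3S,4R,7E,11E)-13-[(tert-butyldiphenylsilyl)oxy]-3-{[(tert-butyldimethylsilyl)oxy]methyl}-3,7,11-trimethyl-4-(prop-1-en-2-yl)trideca-1,7,11-triene | C=C[C@](C)(CO[Si](C)(C)C(C)(C)C)[C@@H](C(C)=C)CC/C(C)=C/CC/C(C)=C/CO[Si](c1ccccc1)(c1ccccc1)C(C)(C)C | intermediate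
18 | (2E,6E,10R,11S)-11-(hydroxymethyl)-3,7,11-trimethyl-10-(prop-1-en-2-yl)trideca-2,6,12-trien-1-ol | C=C[C@](C)(CO)[C@@H](C(C)=C)CC/C(C)=C/CC/C(C)=C/CO | intermediate
19 | methyl 4-chloro-4-oxobutanoate | COC(=O)CCC(Cl)=O | starting material
20 | (2E,6E,10R,11S)-11-(hydroxymethyl)-3,7,11-trimethyl-10-(prop-1-en-2-yl)trideca-2,6,12-trien-1-yl methyl butanedioate | C=C[C@](C)(CO)[C@@H](C(C)=C)CC/C(C)=C/CC/C(C)=C/COC(=O)CCC(=O)OC | intermediate
21 | isovaleryl chloride, 3-methylbutanoyl chloride | CC(C)CC(Cl)=O | starting material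
22 | methyl (2E,6E,10R,11S)-3,7,11-trimethyl-11-{[(3-methylbutanoyl)oxy]methyl}-10-(prop-1-en-2-yl)trideca-2,6,12-trien-1-yl butanedioate | C=C[C@](C)(COC(=O)CC(C)C)[C@@H](C(C)=C)CC/C(C)=C/CC/C(C)=C/COC(=O)CCC(=O)OC | intermediate
23 | catechol boronate of 22: 1,3,2-benzodioxaborol-2-yl group on the terminal carbon (C2) of the former vinyl group, (10R,11S) | B1(CC[C@](C)(COC(=O)CC(C)C)[C@@H](C(C)=C)CC/C(C)=C/CC/C(C)=C/COC(=O)CCC(=O)OC)Oc2ccccc2O1 | intermediate
24 | methyl (2E,6E,10R,11S)-13-hydroxy-3,7,11-trimethyl-11-{[(3-methylbutanoyl)oxy]methyl}-10-(prop-1-en-2-yl)trideca-2,6-dien-1-yl butanedioate | OCC[C@](C)(COC(=O)CC(C)C)[C@@H](C(C)=C)CC/C(C)=C/CC/C(C)=C/COC(=O)CCC(=O)OC | intermediate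
25 | methyl (2E,6E,10R,11S)-3,7,11-trimethyl-11-{[(3-methylbutanoyl)oxy]methyl}-13-oxo-10-(prop-1-en-2-yl)trideca-2,6-dien-1-yl butanedioate | O=CC[C@](C)(COC(=O)CC(C)C)[C@@H](C(C)=C)CC/C(C)=C/CC/C(C)=C/COC(=O)CCC(=O)OC | intermediate
26 | CNP0118741.1: (2R,4S,5R,9S,10R)-2-hydroxy-19-[(3-methylbutanoyl)oxy]labda-7,13E-dien-15-yl methyl butanedioate (2α-OH, 4β-CH2O, 5α-H, 9α-H, 10β-CH3) | COC(=O)CCC(=O)OC/C=C(\C)CC[C@H]1C(C)=CC[C@H]2[C@@](C)(COC(=O)CC(C)C)C[C@H](O)C[C@]12C | target

**Step count and risks**

Total: 18 steps. Longest linear sequence: 15 steps (steps 1–5 and 9–18, from farnesol); steps 6–8 form the three-step side branch from prenyl acetate.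

Steps most likely to fail:

1. Step 18. The cascade may stop after ring A by ene-type proton loss from C20, or the C10 cation may be lost to chloride capture or a hydride shift before ring B closes. Fallback with known chemistry, dividing the two ring closures: from 25, Me2AlCl (CH2Cl2, −78 °C) effects the concerted type 2 carbonyl-ene reaction, established for 5-methylhex-5-enals, to give the monocyclic alcohol methyl (2E,6E)-9-[(1R,2S,4R)-4-hydroxy-2-methyl-2-{[(3-methylbutanoyl)oxy]methyl}-6-methylidenecyclohexyl]-3,7-dimethylnona-2,6-dien-1-yl butanedioate F1, which holds ring A, the C1–C2 bond and an exocyclic C10=C20 alkene. SnCl4 (CH2Cl2, −78 °C) then protonates that alkene through the tin-bound hydroxyl, and the regenerated C10 cation closes ring B onto C8=C9 in a proton-initiated cation–olefin cyclization, returning to the route at 26.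

2. Step 10. Enolisation by the hindered boron reagent may be incomplete, or facial selectivity may be poor, so that the acid is obtained with low enantiomeric purity. Fallback giving up reagent control: from 13, LiN(iPr)2 and Me3SiCl (THF, −78 °C → rt) give the (E)-trimethylsilyl ketene acetal of 13 F2, which rearranges through the same chair (classical Ireland–Claisen rearrangement) and after acidic work-up gives 15 together with its enantiomer, the (2R,3R)-acid F3. The two are separated by preparative chromatography on a chiral stationary phase or as diastereomeric (S)-1-phenylethylammonium salts, returning to the route at 15.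

3. Step 16. Hydroboration may not discriminate well enough between the hindered vinyl group and the isopropenyl group, so that over-hydroboration occurs. Fallback replacing hydroboration by oxidation: from 22, an aldehyde-selective Wacker oxidation (PdCl2(PhCN)2, CuCl2, AgNO2, O2, t-BuOH/MeNO2) oxidises the terminal carbon of the tert-alkyl-substituted vinyl group, aided by the homoallylic acyloxy group, while 1,1-disubstituted and trisubstituted alkenes stay inert. No new compound arises on the way (F0); step 17 is skipped and the route is rejoined at 25.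

Further compounds
F1 | step 18 | methyl (2E,6E)-9-[(1R,2S,4R)-4-hydroxy-2-methyl-2-{[(3-methylbutanoyl)oxy]methyl}-6-methylidenecyclohexyl]-3,7-dimethylnona-2,6-dien-1-yl butanedioate | O[C@H]1C[C@](C)(COC(=O)CC(C)C)[C@@H](C(=C)C1)CC/C(C)=C/CC/C(C)=C/COC(=O)CCC(=O)OC
F2 | step 10 | (E)-trimethylsilyl ketene acetal of 13 (alkyl chain trans to OSiMe3) | CC(C)(C)[Si](C)(C)OC/C(C)=C/CO/C(O[Si](C)(C)C)=C\CC/C(C)=C/CC/C(C)=C/CO[Si](c1ccccc1)(c1ccccc1)C(C)(C)C
F3 | step 10 | (2R,3R)-3-{[(tert-butyldimethylsilyl)oxy]methyl}-2-[(3E,7E)-9-[(tert-butyldiphenylsilyl)oxy]-3,7-dimethylnona-3,7-dien-1-yl]-3-methylpent-4-enoic acid (enantiomer of 15) | C=C[C@@](C)(CO[Si](C)(C)C(C)(C)C)[C@H](C(O)=O)CC/C(C)=C/CC/C(C)=C/CO[Si](c1ccccc1)(c1ccccc1)C(C)(C)C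
F0 | step 16 | none | none
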